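The route rests on disconnecting the C9–C11 bond of the cyclohexane ring C (C8–C9–C11–C12–C13–C14). C9 is the β-carbon of the C7 lactone carbonyl, so a C8-alkylated, C8=C9-unsaturated spiro-δ-lactone accepts a primary C11 radical in a 6-endo-trig reductive cyclisation that closes ring C and sets C9 under control of the spiro centre C10. The precursor carries the finished A-ring enone and a 4-bromo-2-methylidenebutyl chain on C8, whose exocyclic methylene masks the C13 ketone. Angular acetylation of C8, ozonolysis and an intramolecular aldol then build the bicyclo[3.2.1]octane, and methylenation followed by exo-face hydrogenation sets C16.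

Key step: step 12

Remark: ent-kaurane numbering is used throughout (C1 ketone, C2=C3, C4 CMe2, C5 bearing C6H2O, C7 lactone C=O, C8, C9, C10 spiro carbon, C11–C14 ring C, C15 ketone, C16 bearing C17, C20 lactone OCH2); the sense of induction of Rh/(R)-BINAP in step 2 is assigned by analogy with cyclohexenone.

Step 1
Reactants: 1 4,4-dimethylcyclohex-2-en-1-one
Product: 2 4,4-dimethylcyclohexa-2,5-dien-1-one
Conditions: DDQ (1.3 equiv), 1,4-dioxane, reflux
Reagents that add atoms: none
Why: DDQ dehydrogenation of the enone (hydride abstraction from its dienol) should give the symmetric cross-conjugated dienone; no stereocentre is formed.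

Step 2
Reactants: 2 4,4-dimethylcyclohexa-2,5-dien-1-one
Product: 3 (5R)-5-ethenyl-4,4-dimethylcyclohex-2-en-1-one
Conditions: CH2=CHBF3K (1.2 equiv), [Rh(cod)2]PF6 (3 mol%), (R)-BINAP (3.3 mol%), toluene/H2O 4:1, 100 °C
Reagents that add atoms: potassium vinyltrifluoroborate, C=C[B-](F)(F)F.[K+]
Why: Rh-catalysed asymmetric 1,4-addition (Hayashi–Miyaura reaction); the Rh–BINAP alkenyl complex selects one enantiotopic face of the symmetric dienone and sets C5 (R), and a second addition is slowed by the new neighbouring substituent.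

Step 3
Reactants: 3 (5R)-5-ethenyl-4,4-dimethylcyclohex-2-en-1-one
Product: 5 (5S)-5-(hydroxymethyl)-4,4-dimethylcyclohex-2-en-1-one, via aldehyde 4 (not isolated)
Conditions: O3, CH2Cl2/MeOH, −78 °C (Sudan III end point); Me2S; then NaBH4 (0.4 equiv), −78 °C
Reagents that add atoms: ozone, [O-][O+]=O
Why: Ozonolysis should cleave the electron-rich vinyl group in preference to the enone, and borohydride at −78 °C reduces the aldehyde faster than the conjugated ketone and before the α-centre C5 can epimerise.

Step 4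
Reactants: 5 (5S)-5-(hydroxymethyl)-4,4-dimethylcyclohex-2-en-1-one
Product: 6 (5S)-5-{[tert-butyl(dimethyl)silyl]oxymethyl}-4,4-dimethylcyclohex-2-en-1-one
Conditions: TBSCl, imidazole, CH2Cl2, 0 °C to rt
Reagents that add atoms: tert-butyldimethylsilyl chloride, CC(C)(C)[Si](C)(C)Cl
Why: Standard silylation of the primary alcohol; the ether must survive enolate, radical and ozonolysis steps.

Step 5
Reactants: 6 (5S)-5-{[tert-butyl(dimethyl)silyl]oxymethyl}-4,4-dimethylcyclohex-2-en-1-one
Product: 7 (5R,6Z)-5-{[tert-butyl(dimethyl)silyl]oxymethyl}-6-(hydroxymethylidene)-4,4-dimethylcyclohex-2-en-1-one (enol form of the 6-formyl ketone)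
Conditions: NaH, HCO2Et, cat. EtOH, THF, 0 °C to rt; dilute HCl work-up
Reagents that add atoms: ethyl formate, CCOC=O
Why: Claisen formylation at C10, the only enolisable position (C2 is vinylic, C4 quaternary); it brings in C20 and activates C10 for quaternisation.

Step 6
Reactants: 7 (5R,6Z)-5-{[tert-butyl(dimethyl)silyl]oxymethyl}-6-(hydroxymethylidene)-4,4-dimethylcyclohex-2-en-1-one
Product: 8 methyl 3-[(1S,6R)-6-{[tert-butyl(dimethyl)silyl]oxymethyl}-1-formyl-5,5-dimethyl-2-oxocyclohex-3-en-1-yl]propanoate (CHO and CH2OTBS cis)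
Conditions: methyl acrylate (2 equiv), Et3N (0.3 equiv), MeCN, rt
Reagents that add atoms: methyl acrylate, C=CC(=O)OC
Why: Michael addition of the β-keto aldehyde enolate; the acrylate should approach C10 anti to the adjacent CH2OTBS group, so C9 ends trans and the formyl carbon C20 cis to C6, which sets C10.

Step 7
Reactants: 8 methyl 3-[(1S,6R)-6-{[tert-butyl(dimethyl)silyl]oxymethyl}-1-formyl-5,5-dimethyl-2-oxocyclohex-3-en-1-yl]propanoate
Product: 10 (6S,11R)-11-{[tert-butyl(dimethyl)silyl]oxymethyl}-10,10-dimethyl-2-oxaspiro[5.5]undec-8-ene-3,7-dione, via hydroxy ester 9 (not isolated)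
Conditions: NaBH4 (0.35 equiv), MeOH/CH2Cl2, −78 °C; then TsOH·H2O (5 mol%), CH2Cl2, rt
Reagents that add atoms: none
Why: Chemoselective reduction of the non-enolisable aldehyde over the hindered conjugated ketone, then acid-catalysed lactonisation of the C20 alcohol onto the C7 ester to the six-membered lactone.

Step 8
Reactants: 11 dimethyl itaconate
Product: 12 2-methylidenebutane-1,4-diol
Conditions: DIBAL-H (4.5 equiv), CH2Cl2, −78 to 0 °C; Rochelle salt work-up
Reagents that add atoms: none
Why: DIBAL-H reduces both esters by 1,2-addition without touching the 1,1-disubstituted alkene.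

Step 9
Reactants: 12 2-methylidenebutane-1,4-diol
Product: 13 4-bromo-2-(bromomethyl)but-1-ene
Conditions: CBr4 (2.4 equiv), PPh3 (2.4 equiv), CH2Cl2, 0 °C
Reagents that add atoms: carbon tetrabromide, BrC(Br)(Br)Br
Why: Appel bromination of both primary alcohols gives a bis-electrophile with one allylic and one much less reactive homoallylic bromide.

Step 10
Reactants: 10 (6S,11R)-11-{[tert-butyl(dimethyl)silyl]oxymethyl}-10,10-dimethyl-2-oxaspiro[5.5]undec-8-ene-3,7-dione; 13 4-bromo-2-(bromomethyl)but-1-ene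
Product: 15 (6S,11R)-4-(4-bromo-2-methylidenebutyl)-11-{[tert-butyl(dimethyl)silyl]oxymethyl}-10,10-dimethyl-4-(phenylselanyl)-2-oxaspiro[5.5]undec-8-ene-3,7-dione (C8 epimers), via α-phenylselanyl lactone 14 (not isolated)
Conditions: LDA (1.05 equiv), THF, −78 °C; PhSeBr (1.0 equiv); LDA (1.1 equiv), −78 °C; 13 (3 equiv), DMPU, −78 to −30 °C
Reagents that add atoms: phenylselanyl bromide, Br[Se]c1ccccc1
Why: Reich α-selenenylation, then alkylation of the more acidic α-seleno lactone enolate at the allylic bromide of 13; C8 becomes quaternary, so no enolate is left to attack the homoallylic bromide, and the C8 configuration is lost in step 11.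

Step 11
Reactants: 15 (6S,11R)-4-(4-bromo-2-methylidenebutyl)-11-{[tert-butyl(dimethyl)silyl]oxymethyl}-10,10-dimethyl-4-(phenylselanyl)-2-oxaspiro[5.5]undec-8-ene-3,7-dione
Product: 17 (6S,11R)-4-(4-bromo-2-methylidenebutyl)-11-{[tert-butyl(dimethyl)silyl]oxymethyl}-10,10-dimethyl-2-oxaspiro[5.5]undeca-4,8-diene-3,7-dione, via selenoxide 16 (not isolated)
Conditions: 30% H2O2, pyridine, CH2Cl2, 0 °C to rt
Reagents that add atoms: none
Why: Selenoxide syn-elimination; loss of the ring C9–H should give the endocyclic conjugated C8=C9 alkene, the usual course for α-alkyl-α-seleno six-membered lactones.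

Step 12
Reactants: 17 (6S,11R)-4-(4-bromo-2-methylidenebutyl)-11-{[tert-butyl(dimethyl)silyl]oxymethyl}-10,10-dimethyl-2-oxaspiro[5.5]undeca-4,8-diene-3,7-dione
Product: 18 tricyclic methylidene lactone (5R,9R,10S; C8–H epimers): A-ring enone spiro at C10 to the δ-lactone, which is fused at C8–C9 to the 13-methylidenecyclohexane ring C; C11 on the lactone face of C1
Conditions: Bu3SnH (1.3 equiv) and AIBN (0.2 equiv) added over 8 h, benzene (0.005 M), 80 °C
Reagents that add atoms: none
Why: Bu3Sn• abstracts bromine from C11, the primary radical adds to C9, the β-carbon of the C7 lactone carbonyl, and the resulting C8 α-lactone radical takes hydrogen from the stannane. The closest known reaction type is the tin-hydride-mediated Giese-type cyclisation of ω-haloalkyl radicals onto α-substituted acrylates and unsaturated lactones. Ring C (C8–C9–C11–C12–C13–C14) closes in the 6-endo-trig mode. The new C9 stereocentre is controlled by the spiro centre C10: the C5 arm (CH2OTBS next to the gem-dimethyl carbon) blocks one face of the lactone alkene, so C11 bonds on the face of the flat C1 carbonyl arm, while the C8–H centre formed at the same time is erased in step 13. The step needs 6-endo closure to win over 5-exo closure and over direct reduction of the C11 radical; polarity matching (nucleophilic radical, electron-poor β-carbon), the fully substituted α-carbon C8 and slow stannane addition at high dilution should secure it. The homoallyl/cyclopropylcarbinyl rearrangement through C13=CH2 is degenerate and the A-ring enone is out of reach.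

Step 13
Reactants: 18 tricyclic methylidene lactone (5R,9R,10S; C8–H epimers)
Product: 19 8-acetyl tricycle (5R,8S,9S,10S): acetyl on C8 cis to H-9, lactone and ring C cis-fused
Conditions: LDA (1.3 equiv), THF, −78 °C; AcCl (1.5 equiv), −78 °C
Reagents that add atoms: acetyl chloride, CC(Cl)=O
Why: Angular C-acylation of the lithium lactone enolate (C8 is the only acidic site); the electrophile should enter syn to H-9, anti to the ring-C carbon C11 and to the pseudoaxial C1 arm, giving the cis-fused bicycle as in angular alkylation of ring-fusion enolates, which sets C8.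

Step 14
Reactants: 19 8-acetyl tricycle (5R,8S,9S,10S)
Product: 20 triketone (5R,8S,9S,10S): 13-oxo analogue of 19
Conditions: O3, CH2Cl2, −78 °C (Sudan III end point); Me2S, −78 °C to rt
Reagents that add atoms: ozone, [O-][O+]=O
Why: Selective ozonolysis of the electron-rich 1,1-disubstituted alkene over the electron-poor A-ring enone unmasks the C13 ketone.

Step 15
Reactants: 20 triketone (5R,8S,9S,10S)
Product: 21 ketol (5R,8S,9S,10S,13S): 13-hydroxy-15-oxo bicyclo[3.2.1]octane with C16H2 (17-nor target, 6-O-TBS)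
Conditions: KOtBu (0.2 equiv), t-BuOH/THF, 0 °C
Reagents that add atoms: none
Why: Intramolecular aldol addition of the 1,4-diketone under equilibrating, non-nucleophilic base: the methyl-ketone enolate (C16) adds to the C13 ketone, the bridge can only form on the ring-C face that carries the acetyl group so C8 dictates C13, and the alternative bicyclo[2.2.1] aldol is more strained and reversible.

Step 16
Reactants: 21 ketol (5R,8S,9S,10S,13S)
Product: 24 16-methylidene enone (5R,8S,9S,10S,13S; 6-O-TBS), via Mannich base 22 (not isolated), via trimethylammonium iodide 23 (not isolated)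
Conditions: LDA (2.3 equiv), THF, −78 to −30 °C; CH2=NMe2+ I−, −78 °C to rt; then MeI, CH2Cl2, rt; then sat. aq. NaHCO3, rt
Reagents that add atoms: N,N-dimethylmethylideneammonium iodide (Eschenmoser's salt), C=[N+](C)C.[I-]
Why: Eschenmoser α-methylenation at C16, the only enolisable carbon left; once the alkoxide–enolate dianion has formed retro-aldol cleavage is blocked, and quaternisation with E1cB elimination gives the exocyclic enone.

Step 17
Reactants: 24 16-methylidene enone (5R,8S,9S,10S,13S; 6-O-TBS)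
Product: 25 6-O-TBS ether of the target (5R,8S,9S,10S,13S,16R)
Conditions: H2 (1 atm), RhCl(PPh3)3 (10 mol%), benzene, rt
Reagents that add atoms: none
Why: Homogeneous hydrogenation with Wilkinson's catalyst should reduce the unhindered 1,1-disubstituted alkene and leave the hindered C2=C3 enone; H2 is delivered to the exo face of the two-carbon bridge (the side of the 13-OH and C14), so the C17 methyl ends up towards the C11–C12 bridge (16R).

Step 18
Reactants: 25 6-O-TBS ether of the target (5R,8S,9S,10S,13S,16R)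
Product: 26 target CNP0533761.1 (5R,8S,9S,10S,13S,16R)
Conditions: HF·pyridine, THF/pyridine, 0 °C to rt
Reagents that add atoms: none
Why: Mildly acidic fluoride desilylation frees the C6 alcohol without enolising C16 or opening the β-hydroxy ketone.

Compound list
1 | 4,4-dimethylcyclohex-2-en-1-one | CC1(C)CCC(=O)C=C1 | starting material
2 | 4,4-dimethylcyclohexa-2,5-dien-1-one | CC1(C)C=CC(=O)C=C1 | intermediate
3 | (5R)-5-ethenyl-4,4-dimethylcyclohex-2-en-1-one | C1C(=O)C=CC(C)(C)[C@H]1C=C | intermediate
4 | (1S)-2,2-dimethyl-5-oxocyclohex-3-ene-1-carbaldehyde | C1C(=O)C=CC(C)(C)[C@H]1C=O | intermediate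
5 | (5S)-5-(hydroxymethyl)-4,4-dimethylcyclohex-2-en-1-one | C1C(=O)C=CC(C)(C)[C@H]1CO | intermediate
6 | (5S)-5-{[tert-butyl(dimethyl)silyl]oxymethyl}-4,4-dimethylcyclohex-2-en-1-one | C1C(=O)C=CC(C)(C)[C@H]1CO[Si](C)(C)C(C)(C)C | intermediate
7 | (5R,6Z)-5-{[tert-butyl(dimethyl)silyl]oxymethyl}-6-(hydroxymethylidene)-4,4-dimethylcyclohex-2-en-1-one | O/C=C1\C(=O)C=CC(C)(C)[C@H]1CO[Si](C)(C)C(C)(C)C | intermediate
8 | methyl 3-[(1S,6R)-6-{[tert-butyl(dimethyl)silyl]oxymethyl}-1-formyl-5,5-dimethyl-2-oxocyclohex-3-en-1-yl]propanoate | COC(=O)CC[C@]1(C=O)C(=O)C=CC(C)(C)[C@H]1CO[Si](C)(C)C(C)(C)C | intermediate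
9 | methyl 3-[(1S,6R)-6-{[tert-butyl(dimethyl)silyl]oxymethyl}-1-(hydroxymethyl)-5,5-dimethyl-2-oxocyclohex-3-en-1-yl]propanoate | COC(=O)CC[C@]1(CO)C(=O)C=CC(C)(C)[C@H]1CO[Si](C)(C)C(C)(C)C | intermediate
10 | (6S,11R)-11-{[tert-butyl(dimethyl)silyl]oxymethyl}-10,10-dimethyl-2-oxaspiro[5.5]undec-8-ene-3,7-dione | O=C1CC[C@]2(CO1)C(=O)C=CC(C)(C)[C@H]2CO[Si](C)(C)C(C)(C)C | intermediate
11 | dimethyl itaconate | COC(=O)CC(=C)C(=O)OC | starting material
12 | 2-methylidenebutane-1,4-diol | OCCC(=C)CO | intermediate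
13 | 4-bromo-2-(bromomethyl)but-1-ene | BrCCC(=C)CBr | intermediate
14 | 4-(phenylselanyl) derivative of 10 (C8 epimers) | O=C1C([Se]c3ccccc3)C[C@]2(CO1)C(=O)C=CC(C)(C)[C@H]2CO[Si](C)(C)C(C)(C)C | intermediate
15 | (6S,11R)-4-(4-bromo-2-methylidenebutyl)-11-{[tert-butyl(dimethyl)silyl]oxymethyl}-10,10-dimethyl-4-(phenylselanyl)-2-oxaspiro[5.5]undec-8-ene-3,7-dione (C8 epimers) | O=C1C([Se]c3ccccc3)(CC(=C)CCBr)C[C@]2(CO1)C(=O)C=CC(C)(C)[C@H]2CO[Si](C)(C)C(C)(C)C | intermediate
16 | selenoxide of 15 | O=C1C([Se](=O)c3ccccc3)(CC(=C)CCBr)C[C@]2(CO1)C(=O)C=CC(C)(C)[C@H]2CO[Si](C)(C)C(C)(C)C | intermediate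
17 | (6S,11R)-4-(4-bromo-2-methylidenebutyl)-11-{[tert-butyl(dimethyl)silyl]oxymethyl}-10,10-dimethyl-2-oxaspiro[5.5]undeca-4,8-diene-3,7-dione | O=C1C(CC(=C)CCBr)=C[C@]2(CO1)C(=O)C=CC(C)(C)[C@H]2CO[Si](C)(C)C(C)(C)C | intermediate
18 | tricyclic methylidene lactone (5R,9R,10S; C8–H epimers), ring C closed, 13-methylidene | C=C1CC[C@H]2[C@]3(COC(=O)C2C1)C(=O)C=CC(C)(C)[C@H]3CO[Si](C)(C)C(C)(C)C | intermediate
19 | 8-acetyl tricycle (5R,8S,9S,10S), acetyl cis to H-9 | C=C1CC[C@H]2[C@]3(COC(=O)[C@]2(C1)C(C)=O)C(=O)C=CC(C)(C)[C@H]3CO[Si](C)(C)C(C)(C)C | intermediate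
20 | triketone (5R,8S,9S,10S), 13-oxo analogue of 19 | O=C1CC[C@H]2[C@]3(COC(=O)[C@]2(C1)C(C)=O)C(=O)C=CC(C)(C)[C@H]3CO[Si](C)(C)C(C)(C)C | intermediate
21 | ketol (5R,8S,9S,10S,13S), 17-nor target 6-O-TBS ether | C1C(=O)[C@]23C[C@@]1(O)CC[C@H]2[C@]4(COC3=O)C(=O)C=CC(C)(C)[C@H]4CO[Si](C)(C)C(C)(C)C | intermediate
22 | 16-(dimethylaminomethyl) ketol (C16 epimers) | CN(C)CC1C(=O)[C@]23C[C@@]1(O)CC[C@H]2[C@]4(COC3=O)C(=O)C=CC(C)(C)[C@H]4CO[Si](C)(C)C(C)(C)C | intermediate
23 | 16-(trimethylammoniomethyl) ketol iodide | C[N+](C)(C)CC1C(=O)[C@]23C[C@@]1(O)CC[C@H]2[C@]4(COC3=O)C(=O)C=CC(C)(C)[C@H]4CO[Si](C)(C)C(C)(C)C.[I-] | intermediate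
24 | 16-methylidene enone (5R,8S,9S,10S,13S), 6-O-TBS | C=C1C(=O)[C@]23C[C@@]1(O)CC[C@H]2[C@]4(COC3=O)C(=O)C=CC(C)(C)[C@H]4CO[Si](C)(C)C(C)(C)C | intermediate
25 | 6-O-TBS ether of the target (5R,8S,9S,10S,13S,16R) | C[C@H]1C(=O)[C@]23C[C@@]1(O)CC[C@H]2[C@]4(COC3=O)C(=O)C=CC(C)(C)[C@H]4CO[Si](C)(C)C(C)(C)C | intermediate
26 | CNP0533761.1 (5R,8S,9S,10S,13S,16R) | C[C@H]1C(=O)[C@]23C[C@@]1(O)CC[C@H]2[C@]1(COC3=O)C(=O)C=CC(C)(C)[C@H]1CO | target

Total step count: 18. Longest linear sequence: 16 (steps 1–7 and 10–18).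

Steps most likely to fail

1. Step 12. Addition of the primary C11 radical to the neopentyl-type C9 may be slower than hydrogen transfer from the stannane, or closure may occur 5-exo at C8, so that reduced or spiro products form instead of ring C. The fallback replaces the radical by an anion and sets out from 17. Kornblum displacement of the bromide (NaNO2, DMF) should give the nitroalkane F1. DBU in MeCN should then close ring C by intramolecular Michael addition of the nitronate carbon C11 to C9 (6-endo-trig), giving the 11-nitro tricycle F2. Radical denitration (Bu3SnH, AIBN, toluene, 110 °C) returns to the route at 18.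

2. Step 13. The hindered, fully substituted lactone enolate may be O-acylated or quenched by proton transfer from acetyl chloride instead of forming the quaternary C8–C15 bond. The fallback sets out from 18: the same enolate is added to acetaldehyde at −78 °C, an aldol addition that cannot give an O-product, to give the β-hydroxy lactone F3. Dess–Martin oxidation returns to the route at 19. The facial sense of attack is unchanged, so this fallback does not address formation of the trans-fused C8 epimer.

3. Step 11. The selenoxide may eliminate towards the allylic C14–H and give the exocyclic diene instead of the C8=C9 lactone. The fallback builds the C8–C14 bond on an alkene whose position is already fixed and sets out from 10 and 13. Selenenylation of 10 as in step 10 gives 14, now isolated; a second deprotonation and bromination (LDA; BrCCl2CCl2Br) gives the α-bromo-α-seleno lactone F4. H2O2 can then eliminate only into the ring, giving the 4-bromo unsaturated lactone F5. Pd-catalysed borylation of the allylic bromide of 13 (Pd2(dba)3, B2pin2) gives the allylboronate F6, whose two allyl termini are equivalent. Suzuki–Miyaura coupling of F5 with F6 (Pd(PPh3)4, CsF, THF, 60 °C) returns to the route at 17.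

Further compounds
F1 | step 12 | (6S,11R)-11-{[tert-butyl(dimethyl)silyl]oxymethyl}-10,10-dimethyl-4-(2-methylidene-4-nitrobutyl)-2-oxaspiro[5.5]undeca-4,8-diene-3,7-dione | O=C1C(CC(=C)CC[N+](=O)[O-])=C[C@]2(CO1)C(=O)C=CC(C)(C)[C@H]2CO[Si](C)(C)C(C)(C)C
F2 | step 12 | 11-nitro analogue of 18 (C8 and C11 epimers) | C=C1CC([N+](=O)[O-])[C@H]2[C@]3(COC(=O)C2C1)C(=O)C=CC(C)(C)[C@H]3CO[Si](C)(C)C(C)(C)C
F3 | step 13 | 8-(1-hydroxyethyl) analogue of 19 (carbinol epimers) | C=C1CC[C@H]2[C@]3(COC(=O)[C@]2(C1)C(C)O)C(=O)C=CC(C)(C)[C@H]3CO[Si](C)(C)C(C)(C)C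
F4 | step 11 | 4-bromo-4-(phenylselanyl) derivative of 10 (C8 epimers) | O=C1C(Br)([Se]c3ccccc3)C[C@]2(CO1)C(=O)C=CC(C)(C)[C@H]2CO[Si](C)(C)C(C)(C)C
F5 | step 11 | (6R,11R)-4-bromo-11-{[tert-butyl(dimethyl)silyl]oxymethyl}-10,10-dimethyl-2-oxaspiro[5.5]undeca-4,8-diene-3,7-dione | O=C1C(Br)=C[C@]2(CO1)C(=O)C=CC(C)(C)[C@H]2CO[Si](C)(C)C(C)(C)C
F6 | step 11 | 2-[4-bromo-2-methylidenebutyl]-4,4,5,5-tetramethyl-1,3,2-dioxaborolane | BrCCC(=C)CB1OC(C)(C)C(C)(C)O1
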